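**Retrosynthetic overview**
1. Target ⇒ O‑demethylation, Br→CHO exchange on the arene, MeMgBr addition (C4 ketone and C7 ester) and C2=C3 hydrogenation ⇒ a coupled enone.
2. Key disconnection C1–C(benzylic): vinylogous Mukaiyama alkylation of a decalin silyl dienol ether (16 skeletal atoms) with an enantiopure Cr(CO)3‑stabilised 2,4,6‑trimethoxybenzylic cation (17 skeletal atoms).
3. Decalin fragment: 2‑methylcyclohexanone (ring A) + methyl vinyl ketone, asymmetric Robinson annulation (ring B); C7 ester by dienyl triflate carbonylation; C4 oxygen and trans fusion by hydroboration; enone, then dienol ether.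
4. Aryl fragment: resorcinol → C–H borylation/oxidation → 1,3,5‑trimethoxybenzene → acylation → CBS reduction → Cr(CO)3 complex acetate.
5. Ring order: ring A and the benzene ring are bought in; ring B is the only ring built (steps 1–2).

Assumption: the stereodescriptors of the given SMILES are taken at face value (trans‑decalin; C1 side chain anti to the angular methyl; C4–OH and C7 side chain syn to it); decalin carbons are referred to by eudesmane numbering (C1 bears the benzylic carbon, C4 the carbinol, C5 the ring‑fusion H, C7 the side chain, C10 the angular methyl).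

**Decalin fragment**

Step 1
Reactants: 1 2‑methylcyclohexanone (racemic); 2 methyl vinyl ketone
Product: 5 (S)-2-methyl-2-(3-oxobutyl)cyclohexan-1-one, via imine 3 (not isolated), via keto imine 4 (not isolated)
Conditions: (R)-1-phenylethylamine, TsOH (cat.), toluene, Dean–Stark, reflux; then 2, THF, 40 °C; then 20 % aq. AcOH, rt
Reagents that add atoms: none
Why: d'Angelo asymmetric Michael addition; the more substituted enamine tautomer of chiral imine 3 adds to the enone through a compact aza‑ene‑type transition state on the face away from the phenyl group, setting the quaternary C10 as (S).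

Step 2
Reactants: 5 (S)-2-methyl-2-(3-oxobutyl)cyclohexan-1-one
Product: 6 (S)-4a-methyl-4,4a,5,6,7,8-hexahydronaphthalen-2(3H)-one
Conditions: NaOMe, MeOH, 60 °C
Reagents that add atoms: none
Why: Intramolecular aldol condensation (second stage of the Robinson annulation) closes ring B; the quaternary centre is not touched.

Step 3
Reactants: 6 (S)-4a-methyl-4,4a,5,6,7,8-hexahydronaphthalen-2(3H)-one
Product: 7 (S)-4a-methyl-3,4,4a,5,6,7-hexahydronaphthalen-2-yl trifluoromethanesulfonate
Conditions: Tf2O, 2,6-di-tert-butyl-4-methylpyridine, CH2Cl2, 0 °C → rt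
Reagents that add atoms: trifluoromethanesulfonic anhydride, O=S(=O)(OS(=O)(=O)C(F)(F)F)C(F)(F)F
Why: O‑Triflation of the enone with loss of the γ‑proton (C4) gives the linear heteroannular dienyl triflate, as with steroidal 4‑en‑3‑ones; no stereocentre is formed.

Step 4
Reactants: 7 (S)-4a-methyl-3,4,4a,5,6,7-hexahydronaphthalen-2-yl trifluoromethanesulfonate
Product: 8 methyl (S)-4a-methyl-3,4,4a,5,6,7-hexahydronaphthalene-2-carboxylate
Conditions: Pd(OAc)2 (5 mol %), PPh3, CO (1 atm), MeOH, Et3N, DMF, 60 °C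
Reagents that add atoms: carbon monoxide, [C-]#[O+]; methanol, CO
Why: Pd‑catalysed methoxycarbonylation of the vinyl triflate (oxidative addition, CO insertion, methanolysis) installs the C7 carboxyl carbon.

Step 5
Reactants: 8 methyl (S)-4a-methyl-3,4,4a,5,6,7-hexahydronaphthalene-2-carboxylate
Product: 9 methyl (4aS,8S,8aS)-8-hydroxy-4a-methyl-3,4,4a,5,6,7,8,8a-octahydronaphthalene-2-carboxylate
Conditions: BH3·SMe2, THF, 0 °C → rt; then NaOH, H2O2, 0 °C
Reagents that add atoms: hydrogen peroxide, OO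
Why: Brown hydroboration–oxidation; borane adds syn to the electron‑richer γ,δ‑alkene (B at C4, H at C5) from the face opposite the angular methyl, which fixes the trans ring fusion and leaves the enoate.

Step 6
Reactants: 9 methyl (4aS,8S,8aS)-8-hydroxy-4a-methyl-3,4,4a,5,6,7,8,8a-octahydronaphthalene-2-carboxylate
Product: 10 methyl (2S,4aS,8S,8aS)-8-hydroxy-4a-methyldecahydronaphthalene-2-carboxylate
Conditions: H2 (1 atm), Pd/C, EtOAc, rt
Reagents that add atoms: none
Why: Heterogeneous hydrogenation of the enoate from the face opposite the axial angular methyl delivers H‑7 on that face, so the ester ends equatorial and cis to the methyl (also the thermodynamic epimer).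

Step 7
Reactants: 10 methyl (2S,4aS,8S,8aS)-8-hydroxy-4a-methyldecahydronaphthalene-2-carboxylate
Product: 11 methyl (2S,4aS,8aS)-4a-methyl-8-oxodecahydronaphthalene-2-carboxylate
Conditions: Dess–Martin periodinane, NaHCO3, CH2Cl2, rt
Reagents that add atoms: none
Why: Dess–Martin oxidation of the secondary alcohol under buffered, non‑enolising conditions keeps the trans ring fusion at C5.

Step 8
Reactants: 11 methyl (2S,4aS,8aS)-4a-methyl-8-oxodecahydronaphthalene-2-carboxylate
Product: 13 methyl (2S,4aR,8aS)-4a-methyl-8-oxo-1,2,3,4,4a,5,8,8a-octahydronaphthalene-2-carboxylate, via trimethylsilyl enol ether 12 (not isolated)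
Conditions: LiN(i-Pr)2, THF, −78 °C; TMSCl; then Pd(OAc)2 (1.1 equiv), MeCN, rt
Reagents that add atoms: none
Why: Saegusa–Ito oxidation; kinetic deprotonation takes the C3 methylene rather than the ring‑fusion C5–H or the ester α‑CH, so C5 and C7 are preserved and the 2‑en‑4‑one results.

Step 9
Reactants: 13 methyl (2S,4aR,8aS)-4a-methyl-8-oxo-1,2,3,4,4a,5,8,8a-octahydronaphthalene-2-carboxylate
Product: 14 methyl (2S,4aR,8aS)-8-(tert-butyldimethylsilyloxy)-4a-methyl-1,2,3,4,4a,8a-hexahydronaphthalene-2-carboxylate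
Conditions: TBSOTf, Et3N, CH2Cl2, 0 °C → rt
Reagents that add atoms: tert-butyldimethylsilyl trifluoromethanesulfonate, CC(C)(C)[Si](C)(C)OS(=O)(=O)C(F)(F)F
Why: Soft enolisation; the O‑silyl oxocarbenium ion loses the allylic γ‑proton at C1 rather than the hindered ring‑fusion proton at C5 next to the quaternary carbon, giving the linear 1‑silyloxy‑1,3‑diene without touching a stereocentre.

**Aryl fragment**

Step 10
Reactants: 15 resorcinol
Product: 16 1,3-dimethoxybenzene
Conditions: MeI, K2CO3, acetone, reflux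
Reagents that add atoms: iodomethane, CI
Why: Williamson ether synthesis protects both phenols as methyl ethers.

Step 11
Reactants: 16 1,3-dimethoxybenzene
Product: 17 2-(3,5-dimethoxyphenyl)-4,4,5,5-tetramethyl-1,3,2-dioxaborolane
Conditions: [Ir(OMe)(cod)]2 (1.5 mol %), 4,4'-di-tert-butyl-2,2'-bipyridine, B2pin2, hexane, 80 °C
Reagents that add atoms: bis(pinacolato)diboron, CC1(C)OB(OC1(C)C)B1OC(C)(C)C(C)(C)O1
Why: Sterically controlled Ir‑catalysed C–H borylation (Hartwig–Miyaura) occurs only at C5, the one position not ortho to a methoxy group.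

Step 12
Reactants: 17 2-(3,5-dimethoxyphenyl)-4,4,5,5-tetramethyl-1,3,2-dioxaborolane
Product: 18 3,5-dimethoxyphenol
Conditions: H2O2, NaOH, THF/H2O, 0 °C
Reagents that add atoms: hydrogen peroxide, OO
Why: Oxidative 1,2‑aryl migration from boron to oxygen converts the C–B bond into the third phenolic C–O bond.

Step 13
Reactants: 18 3,5-dimethoxyphenol
Product: 19 1,3,5-trimethoxybenzene
Conditions: MeI, K2CO3, acetone, reflux
Reagents that add atoms: iodomethane, CI
Why: Williamson methylation completes the protected phloroglucinol.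

Step 14
Reactants: 19 1,3,5-trimethoxybenzene; 20 3-methylbutanoyl chloride
Product: 21 3-methyl-1-(2,4,6-trimethoxyphenyl)butan-1-one
Conditions: SnCl4, CH2Cl2, −10 °C
Reagents that add atoms: none
Why: Friedel–Crafts acylation of the symmetric, strongly activated arene gives a single ketone; the mild Lewis acid avoids ortho demethylation.

Step 15
Reactants: 21 3-methyl-1-(2,4,6-trimethoxyphenyl)butan-1-one
Product: 22 (R)-3-methyl-1-(2,4,6-trimethoxyphenyl)butan-1-ol
Conditions: (S)-2-methyl-CBS-oxazaborolidine (0.3 equiv), BH3·SMe2, THF, 0 °C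
Reagents that add atoms: none
Why: Corey–Bakshi–Shibata reduction; with the aryl group as the large substituent the (S)-catalyst delivers hydride to give the (R)-carbinol.

Step 16
Reactants: 22 (R)-3-methyl-1-(2,4,6-trimethoxyphenyl)butan-1-ol
Product: 23 tricarbonyl{η6-[(R)-3-methyl-1-(2,4,6-trimethoxyphenyl)butan-1-ol]}chromium
Conditions: Cr(CO)6, n-Bu2O/THF (10:1), reflux, argon, dark
Reagents that add atoms: chromium hexacarbonyl Cr(CO)6, [Cr].[C-]#[O+].[C-]#[O+].[C-]#[O+].[C-]#[O+].[C-]#[O+].[C-]#[O+]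
Why: Thermal arene complexation (Mahaffy–Pauson); the electron‑rich ring displaces three CO ligands, and because both ortho positions are identical there are no planar stereoisomers and the carbinol centre is unchanged.

Step 17
Reactants: 23 tricarbonyl{η6-[(R)-3-methyl-1-(2,4,6-trimethoxyphenyl)butan-1-ol]}chromium
Product: 24 tricarbonyl{η6-[(R)-3-methyl-1-(2,4,6-trimethoxyphenyl)butyl acetate]}chromium
Conditions: Ac2O, pyridine, DMAP (cat.), CH2Cl2, 0 °C → rt, dark
Reagents that add atoms: acetic anhydride, CC(=O)OC(C)=O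
Why: DMAP‑catalysed O‑acylation turns the carbinol into an ionisable leaving group with retention.

**Coupling and endgame**

Step 18
Reactants: 14 methyl (2S,4aR,8aS)-8-(tert-butyldimethylsilyloxy)-4a-methyl-1,2,3,4,4a,8a-hexahydronaphthalene-2-carboxylate; 24 tricarbonyl{η6-[(R)-3-methyl-1-(2,4,6-trimethoxyphenyl)butyl acetate]}chromium
Product: 26 methyl (2S,4aR,5S,8aS)-4a-methyl-5-[(1S)-3-methyl-1-(2,4,6-trimethoxyphenyl)butyl]-8-oxo-1,2,3,4,4a,5,8,8a-octahydronaphthalene-2-carboxylate, via chromium tricarbonyl complex 25 (not isolated)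
Conditions: BF3·OEt2, CH2Cl2, −78 → −30 °C; then air, sunlight, Et2O, rt
Reagents that add atoms: none
Why: Vinylogous Mukaiyama alkylation (SN1); the acetate ionises anti to chromium and the Cr(CO)3‑stabilised cation is attacked exo by the γ‑terminus C1 of the dienol ether on its face anti to the angular methyl, so the benzylic centre forms with net retention and the C1 substituent lands trans to the methyl, after which air and light strip the metal.

Step 19
Reactants: 26 methyl (2S,4aR,5S,8aS)-4a-methyl-5-[(1S)-3-methyl-1-(2,4,6-trimethoxyphenyl)butyl]-8-oxo-1,2,3,4,4a,5,8,8a-octahydronaphthalene-2-carboxylate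
Product: 27 methyl (2S,4aR,5S,8aS)-4a-methyl-5-[(1S)-3-methyl-1-(2,4,6-trimethoxyphenyl)butyl]-8-oxodecahydronaphthalene-2-carboxylate
Conditions: H2 (1 atm), Pd/C, EtOAc, rt
Reagents that add atoms: none
Why: Chemoselective heterogeneous hydrogenation of the conjugated C2=C3 bond; no stereocentre is created and neutral conditions leave C5 alone.

Step 20
Reactants: 27 methyl (2S,4aR,5S,8aS)-4a-methyl-5-[(1S)-3-methyl-1-(2,4,6-trimethoxyphenyl)butyl]-8-oxodecahydronaphthalene-2-carboxylate
Product: 28 (1R,4S,4aR,7S,8aS)-7-(2-hydroxypropan-2-yl)-1,4a-dimethyl-4-[(1S)-3-methyl-1-(2,4,6-trimethoxyphenyl)butyl]decahydronaphthalen-1-ol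
Conditions: MeMgBr (8 equiv), CeCl3, THF, −78 → 0 °C; aq. NH4Cl
Reagents that add atoms: methylmagnesium bromide, C[Mg]Br
Why: Grignard addition with cerium trichloride to suppress enolisation; methyl attacks the C4 ketone equatorially, away from the syn‑axial angular methyl, giving the axial C4–OH cis to that methyl, while the ester takes two methyls to form the C7 carbinol.

Step 21
Reactants: 28 (1R,4S,4aR,7S,8aS)-7-(2-hydroxypropan-2-yl)-1,4a-dimethyl-4-[(1S)-3-methyl-1-(2,4,6-trimethoxyphenyl)butyl]decahydronaphthalen-1-ol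
Product: 29 (1R,4S,4aR,7S,8aS)-4-[(1S)-1-(3,5-dibromo-2,4,6-trimethoxyphenyl)-3-methylbutyl]-7-(2-hydroxypropan-2-yl)-1,4a-dimethyldecahydronaphthalen-1-ol
Conditions: N-bromosuccinimide (2.1 equiv), MeCN, 0 °C
Reagents that add atoms: N-bromosuccinimide, O=C1CCC(=O)N1Br
Why: Electrophilic aromatic bromination fills the only two free, strongly activated ring positions; the tertiary alcohols are inert.

Step 22
Reactants: 29 (1R,4S,4aR,7S,8aS)-4-[(1S)-1-(3,5-dibromo-2,4,6-trimethoxyphenyl)-3-methylbutyl]-7-(2-hydroxypropan-2-yl)-1,4a-dimethyldecahydronaphthalen-1-ol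
Product: 30 5-{(1S)-1-[(1S,4R,4aS,6S,8aR)-4-hydroxy-6-(2-hydroxypropan-2-yl)-4,8a-dimethyldecahydronaphthalen-1-yl]-3-methylbutyl}-2,4,6-trimethoxybenzene-1,3-dicarbaldehyde
Conditions: t-BuLi (7 equiv), THF, −78 °C; DMF, −78 °C → rt; aq. NH4Cl
Reagents that add atoms: N,N-dimethylformamide, CN(C)C=O
Why: Double bromine–lithium exchange (after deprotonation of both carbinols) and Bouveault formylation; each aryllithium is flanked and stabilised by two methoxy groups.

Step 23
Reactants: 30 5-{(1S)-1-[(1S,4R,4aS,6S,8aR)-4-hydroxy-6-(2-hydroxypropan-2-yl)-4,8a-dimethyldecahydronaphthalen-1-yl]-3-methylbutyl}-2,4,6-trimethoxybenzene-1,3-dicarbaldehyde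
Product: 31 2,4,6-trihydroxy-5-{(1S)-1-[(1S,4R,4aS,6S,8aR)-4-hydroxy-6-(2-hydroxypropan-2-yl)-4,8a-dimethyldecahydronaphthalen-1-yl]-3-methylbutyl}benzene-1,3-dicarbaldehyde
Conditions: NaSEt (excess), DMF, 110 °C; then dilute HCl, 0 °C
Reagents that add atoms: none
Why: Thiolate SN2 demethylation of the three aryl methyl ethers, each activated by an ortho formyl group; non‑acidic conditions spare the two tertiary alcohols.

**Compound list**
1 | 2-methylcyclohexanone (racemic) | CC1CCCCC1=O | starting material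
2 | methyl vinyl ketone (but-3-en-2-one) | C=CC(C)=O | starting material
3 | 2-methyl-N-[(R)-1-phenylethyl]cyclohexan-1-imine (ring centre equilibrating) | C[C@@H](N=C1CCCCC1C)c1ccccc1 | intermediate
4 | 4-[(1S)-1-methyl-2-{[(1R)-1-phenylethyl]imino}cyclohexyl]butan-2-one | C[C@@H](N=C1CCCC[C@@]1(C)CCC(C)=O)c1ccccc1 | intermediate
5 | (S)-2-methyl-2-(3-oxobutyl)cyclohexan-1-one | CC(=O)CC[C@]1(C)CCCCC1=O | intermediate
6 | (S)-4a-methyl-4,4a,5,6,7,8-hexahydronaphthalen-2(3H)-one | C1CCCC2=CC(=O)CC[C@]12C | intermediate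
7 | (S)-4a-methyl-3,4,4a,5,6,7-hexahydronaphthalen-2-yl trifluoromethanesulfonate | C1CCC=C2C=C(OS(=O)(=O)C(F)(F)F)CC[C@]12C | intermediate
8 | methyl (S)-4a-methyl-3,4,4a,5,6,7-hexahydronaphthalene-2-carboxylate | C1CCC=C2C=C(C(=O)OC)CC[C@]12C | intermediate
9 | methyl (4aS,8S,8aS)-8-hydroxy-4a-methyl-3,4,4a,5,6,7,8,8a-octahydronaphthalene-2-carboxylate (trans‑fused; OH trans to the angular methyl) | C1CC[C@H](O)[C@H]2C=C(C(=O)OC)CC[C@]12C | intermediate
10 | methyl (2S,4aS,8S,8aS)-8-hydroxy-4a-methyldecahydronaphthalene-2-carboxylate (ester cis to the angular methyl) | C1CC[C@H](O)[C@H]2C[C@@H](C(=O)OC)CC[C@]12C | intermediate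
11 | methyl (2S,4aS,8aS)-4a-methyl-8-oxodecahydronaphthalene-2-carboxylate | C1CCC(=O)[C@H]2C[C@@H](C(=O)OC)CC[C@]12C | intermediate
12 | methyl (2S,4aS,8aS)-4a-methyl-8-(trimethylsilyloxy)-1,2,3,4,4a,5,6,8a-octahydronaphthalene-2-carboxylate | C1CC=C(O[Si](C)(C)C)[C@H]2C[C@@H](C(=O)OC)CC[C@]12C | intermediate
13 | methyl (2S,4aR,8aS)-4a-methyl-8-oxo-1,2,3,4,4a,5,8,8a-octahydronaphthalene-2-carboxylate | C1C=CC(=O)[C@H]2C[C@@H](C(=O)OC)CC[C@]12C | intermediate
14 | methyl (2S,4aR,8aS)-8-(tert-butyldimethylsilyloxy)-4a-methyl-1,2,3,4,4a,8a-hexahydronaphthalene-2-carboxylate | C1=CC=C(O[Si](C)(C)C(C)(C)C)[C@H]2C[C@@H](C(=O)OC)CC[C@]12C | intermediate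
15 | resorcinol (benzene-1,3-diol) | Oc1cccc(O)c1 | starting material
16 | 1,3-dimethoxybenzene | COc1cccc(OC)c1 | intermediate
17 | 2-(3,5-dimethoxyphenyl)-4,4,5,5-tetramethyl-1,3,2-dioxaborolane | COc1cc(OC)cc(c1)B1OC(C)(C)C(C)(C)O1 | intermediate
18 | 3,5-dimethoxyphenol | COc1cc(O)cc(OC)c1 | intermediate
19 | 1,3,5-trimethoxybenzene | COc1cc(OC)cc(OC)c1 | intermediate
20 | 3-methylbutanoyl chloride (isovaleryl chloride) | CC(C)CC(Cl)=O | starting material
21 | 3-methyl-1-(2,4,6-trimethoxyphenyl)butan-1-one | CC(C)CC(=O)c1c(OC)cc(OC)cc1OC | intermediate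
22 | (R)-3-methyl-1-(2,4,6-trimethoxyphenyl)butan-1-ol | CC(C)C[C@H](c1c(OC)cc(OC)cc1OC)O | intermediate
23 | tricarbonyl{η6-[(R)-3-methyl-1-(2,4,6-trimethoxyphenyl)butan-1-ol]}chromium | CC(C)C[C@H](c1c(OC)cc(OC)cc1OC)O.[C-]#[O+].[C-]#[O+].[C-]#[O+].[Cr] | intermediate
24 | tricarbonyl{η6-[(R)-3-methyl-1-(2,4,6-trimethoxyphenyl)butyl acetate]}chromium | CC(C)C[C@H](c1c(OC)cc(OC)cc1OC)OC(C)=O.[C-]#[O+].[C-]#[O+].[C-]#[O+].[Cr] | intermediate
25 | tricarbonyl(η6-arene)chromium complex of coupled enone 26 | CC(C)C[C@H](c1c(OC)cc(OC)cc1OC)[C@@H]1C=CC(=O)[C@H]2C[C@@H](C(=O)OC)CC[C@]12C.[C-]#[O+].[C-]#[O+].[C-]#[O+].[Cr] | intermediate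
26 | methyl (2S,4aR,5S,8aS)-4a-methyl-5-[(1S)-3-methyl-1-(2,4,6-trimethoxyphenyl)butyl]-8-oxo-1,2,3,4,4a,5,8,8a-octahydronaphthalene-2-carboxylate | CC(C)C[C@H](c1c(OC)cc(OC)cc1OC)[C@@H]1C=CC(=O)[C@H]2C[C@@H](C(=O)OC)CC[C@]12C | intermediate
27 | methyl (2S,4aR,5S,8aS)-4a-methyl-5-[(1S)-3-methyl-1-(2,4,6-trimethoxyphenyl)butyl]-8-oxodecahydronaphthalene-2-carboxylate | CC(C)C[C@H](c1c(OC)cc(OC)cc1OC)[C@@H]1CCC(=O)[C@H]2C[C@@H](C(=O)OC)CC[C@]12C | intermediate
28 | (1R,4S,4aR,7S,8aS)-7-(2-hydroxypropan-2-yl)-1,4a-dimethyl-4-[(1S)-3-methyl-1-(2,4,6-trimethoxyphenyl)butyl]decahydronaphthalen-1-ol | CC(C)C[C@H](c1c(OC)cc(OC)cc1OC)[C@@H]1CC[C@@](C)(O)[C@H]2C[C@@H](C(C)(C)O)CC[C@]12C | intermediate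
29 | (1R,4S,4aR,7S,8aS)-4-[(1S)-1-(3,5-dibromo-2,4,6-trimethoxyphenyl)-3-methylbutyl]-7-(2-hydroxypropan-2-yl)-1,4a-dimethyldecahydronaphthalen-1-ol | CC(C)C[C@H](c1c(OC)c(Br)c(OC)c(Br)c1OC)[C@@H]1CC[C@@](C)(O)[C@H]2C[C@@H](C(C)(C)O)CC[C@]12C | intermediate
30 | 5-{(1S)-1-[(1S,4R,4aS,6S,8aR)-4-hydroxy-6-(2-hydroxypropan-2-yl)-4,8a-dimethyldecahydronaphthalen-1-yl]-3-methylbutyl}-2,4,6-trimethoxybenzene-1,3-dicarbaldehyde | CC(C)C[C@H](c1c(OC)c(C=O)c(OC)c(C=O)c1OC)[C@@H]1CC[C@@](C)(O)[C@H]2C[C@@H](C(C)(C)O)CC[C@]12C | intermediate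
31 | CNP0409870.3: 2,4,6-trihydroxy-5-{(1S)-1-[(1S,4R,4aS,6S,8aR)-4-hydroxy-6-(2-hydroxypropan-2-yl)-4,8a-dimethyldecahydronaphthalen-1-yl]-3-methylbutyl}benzene-1,3-dicarbaldehyde | CC(C)C[C@H](c1c(O)c(C=O)c(O)c(C=O)c1O)[C@@H]1CC[C@@](C)(O)[C@H]2C[C@@H](C(C)(C)O)CC[C@]12C | target

**Step count**
Total steps: 23. Longest linear sequence: 15 steps (steps 1–9, then 18–23). The aryl branch is 8 steps (10–17) before the coupling.

**Three steps most likely to fail, with fallbacks**

Step 9 (regiochemistry of dienol ether formation). Et3N may remove the ring‑fusion α'‑proton at C5 instead of the γ‑proton at C1, giving the cross‑conjugated isomer. The fallback sets out from enone 13 and goes through the deconjugated ketone, where the only activated methylene is C3. Ethylene glycol and TsOH (benzene, Dean–Stark) convert 13, with double‑bond migration, into the 1‑ene dioxolane F1. PPTS in wet acetone at 0 °C releases the β,γ‑unsaturated ketone F2 without reconjugation. LiN(i-Pr)2 at −78 °C then removes the doubly activated C3–H, and TBSCl/HMPA traps the linear dienolate on oxygen, returning to 14.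

Step 18 (the fragment coupling). The hindered, neopentyl‑type C1 may lose out to attack at C3, or the cation may rotate and erode the benzylic configuration. The fallback replaces the chromium‑stabilised cation by an ortho‑quinone methide under chiral Brønsted acid control; it sets out from ketone 21 and dienol ether 14. BCl3 (CH2Cl2, −78 °C) removes one ortho methyl group of 21 by chelation to give hydroxy ketone F3, and NaBH4 in MeOH gives the ortho‑hydroxybenzyl alcohol F4. TRIP (3,3'-bis(2,4,6-triisopropylphenyl)-BINOL phosphoric acid, toluene, molecular sieves, 0 °C; the catalyst enantiomer is chosen by a matched/mismatched screen) dehydrates F4 to the ortho‑quinone methide F5. F5, hydrogen‑bonded to the catalyst, takes up 14 at C1 in a vinylogous Mukaiyama–Michael addition to give phenol F6. MeI/K2CO3 in acetone then re‑methylates the phenol and the route is rejoined at 26.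

Step 22 (double bromine–lithium exchange and formylation). Generating two aryllithium sites next to two lithium alkoxides may stall at the mono‑aldehyde or give protodebromination. The fallback sets out from dibromide 29 and uses cross‑coupling followed by oxidative cleavage. PdCl2(dppf), CH2=CHBF3K and K2CO3 (THF/H2O, 80 °C) give the divinyl arene F7 in a double Suzuki–Miyaura coupling. OsO4 (cat.)/NaIO4 with 2,6‑lutidine in dioxane/H2O (Lemieux–Johnson cleavage) then gives dialdehyde 30, where the route is rejoined.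

**Further compounds**
F1 | step 9 | methyl (2S,4aR,8aS)-8,8-(ethylenedioxy)-4a-methyl-1,2,3,4,4a,7,8,8a-octahydronaphthalene-2-carboxylate (1‑ene dioxolane of the deconjugated ketone) | C1=CCC3(OCCO3)[C@H]2C[C@@H](C(=O)OC)CC[C@]12C
F2 | step 9 | methyl (2S,4aR,8aS)-4a-methyl-8-oxo-1,2,3,4,4a,7,8,8a-octahydronaphthalene-2-carboxylate | C1=CCC(=O)[C@H]2C[C@@H](C(=O)OC)CC[C@]12C
F3 | step 18 | 1-(2-hydroxy-4,6-dimethoxyphenyl)-3-methylbutan-1-one | CC(C)CC(=O)c1c(O)cc(OC)cc1OC
F4 | step 18 | 2-(1-hydroxy-3-methylbutyl)-3,5-dimethoxyphenol (racemic) | CC(C)CC(O)c1c(O)cc(OC)cc1OC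
F5 | step 18 | 3,5-dimethoxy-6-(3-methylbutylidene)cyclohexa-2,4-dien-1-one (ortho‑quinone methide) | CC(C)CC=C1C(=O)C=C(OC)C=C1OC
F6 | step 18 | methyl (2S,4aR,5S,8aS)-5-[(1S)-1-(2-hydroxy-4,6-dimethoxyphenyl)-3-methylbutyl]-4a-methyl-8-oxo-1,2,3,4,4a,5,8,8a-octahydronaphthalene-2-carboxylate | CC(C)C[C@H](c1c(O)cc(OC)cc1OC)[C@@H]1C=CC(=O)[C@H]2C[C@@H](C(=O)OC)CC[C@]12C
F7 | step 22 | (1R,4S,4aR,7S,8aS)-4-[(1S)-1-(3,5-diethenyl-2,4,6-trimethoxyphenyl)-3-methylbutyl]-7-(2-hydroxypropan-2-yl)-1,4a-dimethyldecahydronaphthalen-1-ol | CC(C)C[C@H](c1c(OC)c(C=C)c(OC)c(C=C)c1OC)[C@@H]1CC[C@@](C)(O)[C@H]2C[C@@H](C(C)(C)O)CC[C@]12C
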